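The readings are simulated with made-up constants, noise included.

In a one-step world a flask has one clock, and the vessel changes nothing.

| setting | north-west | south | north | Friday's | Wednesday's | Monday's | Thursday's |
|---|---|---|---|---|---|---|---|
| substrate | 10 mM | 10 mM | 10 mM | 10 mM | 10 mM | 10 mM (fed, over 40.0 min) | 10 mM |
| precatalyst | 2 mol% | 2 mol% | 2 mol% | 2 mol% | 2 mol% | 2 mol% | 2 mol% |
| impurity | 55 µM | 28 µM | 41 µM | 55 µM | 55 µM | 55 µM | 55 µM |
| remark | run made earlier | run made earlier | run made earlier | a closed flask charged with all of it at once and left for 50 min | one stirred flow tank at steady state, fed with the mixture as stated, mean residence time 500 min | all but substrate at the start; substrate goes in evenly over 40.0 min, the run ends at 50 min | one stirred flow tank at steady state, fed with the mixture as stated, mean residence time 50 min |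
| time |  |  |  | 50 min |  | 50 min |  |

- north-west (time / min: target / %, side product / %): 2.50: 0.2, 89.1; 5.00: 0.7, 99.7; 8.00: 1.0, 99.1; 15.0: 0.3, 100.4; 30.0: 0, 98.6
- south (time / min: target / %, side product / %): 4.00: 1.1, 98.1; 10.0: 0, 102.0; 20.0: 0.7, 100.9; 30.0: 0, 99.5; 40.0: 0.7, 96.7
- north (time / min: target / %, side product / %): 4.00: 0.8, 97.8; 10.0: 0, 100.6; 20.0: 1.1, 102.1; 30.0: 0.1, 100.5; 40.0: 0, 99.1

(standard deviation of a reading: 1 percentage point)

- the set-up with the highest share of target in all that became target or side product, at the outlet or at the end ("none" if the first two lie within 2 percentage points) (Friday's / Wednesday's / Monday's / Thursday's / none)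
- share of target in all that became target or side product, at the outlet or at the end, Friday's
- share of target in all that became target or side product, at the outlet or at the end, Wednesday's
- share of target in all that became target or side product, at the outlet or at the end, Monday's
- share of target in all that became target or side product, at the outlet or at the end, Thursday's

The readings look like that world: by 5.00 min in the north-west run, side product holds nearly all of the substrate charged. So I take from its 89.1% at 2.50 min the clock, the first-order rate constant of substrate's loss to side product, 0.887 /min, as a reading. Substrate then lives 1.13 min on average.

If a catalyst takes substrate at a steady pace r, first order in substrate by my assumption, the share of target is r/(r + clock), at any substrate level in that flask. The target readings scatter around nothing, so r is small in the first minutes.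

But by 5.00 min the clock leaves 1.19% of the substrate, so the later readings watch a flask with hardly any substrate and say little about an older catalyst. A precatalyst may need time, much like an induction period.

So I rank the set-ups by the age of the mixture that substrate meets: 1.13 min in Friday's flask, about 21.1 min in Monday's, 50 min in Thursday's tank and 500 min in Wednesday's. My order runs from Wednesday's down to Friday's, with the size open.

The forecast parts from that order, giving none, with 0.4% for Friday's, 0.6% for Wednesday's, 0.5% for Monday's and 0.5% for Thursday's: “I expect about 0.4% everywhere”.

The flask gives Wednesday's: 21.7% there, 5.71% for Thursday's, 1.76% for Monday's and 0.130% for Friday's.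

    substrate + free catalyst → free catalyst + target (k = 35.6 /M/s)
    substrate → side product (k = 0.0152 /s)
    free catalyst + impurity → spent catalyst A (k = 1240 /M/s)
    precatalyst → free catalyst (k = 2.25 × 10⁻⁴ /s)
    substrate + free catalyst → spent catalyst B (k = 0.0182 /M/s)

Substrate's half-life by its loss to side product is 0.76 min, against 51 min for precatalyst's conversion into free catalyst, and Wednesday's tank holds its mixture for 500 min on average. Set against the clock of 0.887 /min, Wednesday's share reads as a catalytic pace of 0.245 /min and Thursday's as 0.0537 /min, a factor of 4.56.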